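Add the left-handed product and the left-handed substrate of Saturday's flask at 2.50 min: they come to 56.2% of the charge, from a left-handed charge of 50.0%, which cannot be unless handedness changes inside the flask.

- Saturday's: left-handed substrate 0.77 M; right-handed substrate 0.77 M; coupling partner 1.93 M; free catalyst 7.7 mM; impurity 2.7 mM; the very flask that is asked about, followed so far
- flask: left-handed substrate 0.77 M; coupling partner 1.93 M; free catalyst 7.7 mM; impurity 2.7 mM; right-handed substrate 0.77 M; time 30 min

Saturday's run (percent of the left-handed substrate and right-handed substrate together charged)

| time / min | left-handed substrate / % | right-handed substrate / % | left-handed product / % |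
|---|---|---|---|
| 0.667 | 12.9 | 16.2 | 40.9 |
| 1.33 | 8.1 | 9.4 | 47.5 |
| 2.50 | 5.3 | 6.0 | 50.9 |
| 5.00 | 3.0 | 2.8 | 51.1 |
| 10.0 | 2.0 | 2.2 | 49.6 |

(scatter of a reading: 0.5 percentage points)

- free catalyst is single-handed; left-handed substrate and right-handed substrate are mirror images of each other, charged as a racemate, each of them at the stated concentration
- the earlier runs were read with a standard deviation of 0.5 percentage points
- an excess is below zero if the other one leads

* part of the left-handed substrate and right-handed substrate charged together that has reacted at 30 min
* excess of left-handed product over right-handed product in the product at 30 min
* excess of right-handed substrate over left-handed substrate among what is left of the two at 30 min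

Saturday's run is this same flask followed so far, so work from it. Take the right-handed product as what the three readings leave of the charge, and form the excess of left-handed over right-handed product: 8.49% at 5.00 min, 3.55% at 10.0 min. Total product moves from 94.2% to 95.8% meanwhile, so the excess is being lost, not diluted.

Read from these a halving time of the excess, 3.97 min, and divide the run by it: the halving count, 7.55, says how many times a product excess halves over the run. Since the halving time is shorter than the run, carry the last excess forward to 30 min: my figure is 0.108%, a reading with the scatter of its parents.

Now test the one number on the substrates. Their sum falls from 11.3% to 5.80% between 2.50 min and 5.00 min, then merely to 4.20% by 10.0 min. That tail lies outside the count, so the count gives no figure for c.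

The forecast, judging that “The product is therefore racemizing”, gave 97.5% (96% to 98.8%) for c, 0.5% (0% to 2.5%) for eP and 2% (−2% to 8%) for eS. My eP is lower, inside its range.

The flask gives 97.4%, 0.250% and 0.0668%, each inside those ranges.

    left-handed substrate ⇌ right-handed substrate (k = 0.0274 /s)
    coupling partner + free catalyst + right-handed substrate → free catalyst + right-handed product (k = 4.88 /M²/s)
    coupling partner + free catalyst + left-handed substrate → free catalyst + left-handed product (k = 8.37 /M²/s)
    left-handed product ⇌ right-handed product (k = 0.00134 /s)
    free catalyst + impurity → spent catalyst (k = 317 /M/s)
    2 coupling partner → self-condensation product (k = 0.00411 /M/s)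

In this flask the half-life of left-handed substrate by coupling, 0.29 min at 0.249 min, is shorter than the relaxation half-life of the two products, 4.31 min, and that is short against 30 min. That relaxation half-life goes into the run 6.96 times, fewer than my count of 7.55 read from scattered readings, and the eP of this flask stands above my figure of 0.108%.

Take the neighbour charged with 0.0031 M of free catalyst: same time, same count 7.55, so expect a small excess. It gives 0.585% at 49.6% reacted.

(The data are calculated from invented constants, and the scatter is random.)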